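**Retrosynthetic overview**

1. Target 16 ⇐ 15 ⇐ 14: only reductions remain after the core is built (ketone to carbinol under reagent control, then conjugated ester and acetate to the two allylic alcohols).
2. 14 ⇐ 13: one photoredox radical-polar crossover forms the CH2–CH2 bond of the three-carbon bridge (7-endo, oxepane ring first) and then the tertiary C–O bond of the lactone (1,4-dioxan-2-one ring second). This gives the whole 6,8-dioxabicyclo[3.2.2]nonane core from an acyclic bromomethyl ketone.
3. Enabling feature: the ring-ether oxygen joins a quaternary carbon, which carries both the lactone carbonyl and the carbinol carbon (a latent ketone whose CH2 neighbour is a latent α-keto radical), to a CH carbon bearing a C(CH3)(O-acyl)–CH2 unit, which is a lactonised isopropenyl group. Through that oxygen the radical carbon and the alkene CH2 are 1,7-related, and the ester oxygen and the substituted alkene carbon are 1,6-related.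
4. 13 ⇐ 7 by Michael addition to acrolein (quaternary center), Z-selective olefination and α-bromination; 7 ⇐ 4 + 6 by O–H insertion (the hindered ether bond).
5. 4 ⇐ neryl acetate 1 by asymmetric epoxidation of the distal alkene and epoxide-to-allylic-alcohol isomerisation.

Key step: step 8

Remark: the pseudoenantiomer of the cinchona catalyst in step 5 that gives the (R) epimer at the quaternary carbon is chosen by trial.

**Route**

Step 1
Reactants: 1 neryl acetate
Product: 2 (S)-6,7-epoxyneryl acetate
Conditions: ent-Shi ketone (L-fructose-derived, 0.3 equiv), KHSO5 (Oxone), K2CO3, Bu4NHSO4, aq. Na2B4O7/Na2EDTA buffer, MeCN–CH2(OMe)2, 0 °C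
Reagents that add atoms: potassium peroxymonosulfate, [K+].[O-]S(=O)(=O)OO
Why: Shi asymmetric epoxidation, in which the chiral dioxirane attacks the more electron-rich distal trisubstituted alkene (the proximal one is deactivated by the allylic acetate) through the spiro transition state, which should set the (S) configuration at the secondary epoxide carbon.

Step 2
Reactants: 2 (S)-6,7-epoxyneryl acetate
Product: 4 (2Z,6S)-6-hydroxy-3,7-dimethylocta-2,7-dien-1-yl acetate, via allylic trimethylsilyl ether 3 (not isolated)
Conditions: TMSOTf, DBU, toluene, −40 °C to rt; then citric acid, MeOH, rt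
Reagents that add atoms: none
Why: Silyl triflate/amidine isomerisation of an epoxide to an allylic alcohol, in which O-silylation, cleavage of the tertiary C–O bond and loss of a methyl proton to DBU give the isopropenyl carbinol silyl ether with the secondary C–O bond, and so the (S) center, untouched, and mild acid then removes the silyl group.

Step 3
Reactants: 5 tert-butyl acetoacetate
Product: 6 tert-butyl 2-diazo-3-oxobutanoate
Conditions: 4-AcNHC6H4SO2N3, Et3N, MeCN, 0 °C to rt
Reagents that add atoms: 4-acetamidobenzenesulfonyl azide, CC(=O)Nc1ccc(cc1)S(=O)(=O)N=[N+]=[N-]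
Why: Regitz diazo transfer to the active methylene group of a β-keto ester.

Step 4
Reactants: 4 (2Z,6S)-6-hydroxy-3,7-dimethylocta-2,7-dien-1-yl acetate; 6 tert-butyl 2-diazo-3-oxobutanoate
Product: 7 α-alkoxy β-keto ester (both epimers at the labile α-carbon)
Conditions: Rh2(esp)2 (0.5 mol %), CH2Cl2, 0 °C, slow addition of 6; then Et3N (2 mol %), 0 °C, 10 min
Reagents that add atoms: none
Why: Rhodium-carbenoid O–H insertion, which is much faster than cyclopropanation and leaves the carbinol center untouched; the mixture is kept cold and the first-formed enol is tautomerised at once because that enol is an allyl vinyl ether that could undergo a [3,3] shift on warming.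

Step 5
Reactants: 7 α-alkoxy β-keto ester; 8 acrolein
Product: 9 (R)-configured quaternary keto ester aldehyde
Conditions: 8 (3 equiv), 9-O-(9-phenanthryl)cupreine or 9-O-(9-phenanthryl)cupreidine (10 mol %, the one that leads to (2R)-9), CH2Cl2, −24 °C
Reagents that add atoms: none
Why: Cinchona-alkaloid-catalysed Michael addition of an α-substituted β-keto ester to an enal, in which the bifunctional catalyst (quinuclidine base, phenolic OH) selects the enol face and should set the (R) quaternary carbon; the resident center makes the two possible products diastereomers, and the low temperature holds back the sigmatropic shift of the enol.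

Step 6
Reactants: 9 (R)-configured quaternary keto ester aldehyde; 10 ethyl 2-[bis(2,2,2-trifluoroethoxy)phosphoryl]propanoate
Product: 11 (Z)-enoate methyl ketone
Conditions: 10, KN(SiMe3)2, 18-crown-6, THF, −78 °C
Reagents that add atoms: none
Why: Still–Gennari olefination, in which the phosphonate anion reacts only with the aldehyde and gives under kinetic control the (Z)-2-methyl enoate that later becomes the (Z)-hydroxymethyl alkene.

Step 7
Reactants: 11 (Z)-enoate methyl ketone
Product: 13 bromomethyl ketone, via trimethylsilyl enol ether 12 (not isolated)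
Conditions: TMSOTf, Et3N, CH2Cl2, −20 °C; then NBS, THF, −78 °C
Reagents that add atoms: N-bromosuccinimide, O=C1CCC(=O)N1Br
Why: Soft enolisation can go only toward the methyl group because the other α-carbon is quaternary, and electrophilic bromination of the silyl enol ether by NBS is far faster than attack on any of the three alkenes.

Step 8
Reactants: 13 bromomethyl ketone
Product: 14 bicyclic keto lactone
Conditions: fac-Ir(ppy)3 (1 mol %), K2HPO4 (1.5 equiv), MeCN (0.01 M), blue LEDs (450 nm), 25 °C
Reagents that add atoms: none
Why: Proposed new method: photoexcited Ir(ppy)3 (trivalent iridium) reduces the C–Br bond of 13 to an electrophilic α-keto radical at the former bromomethyl carbon, which adds to the CH2 end of the electron-rich isopropenyl group and so closes the oxepan-3-one ring in the 7-endo-trig mode while forming the CH2–CH2 bond; the tertiary radical so formed is oxidised by tetravalent iridium (or takes up bromine from 13 and ionises) to a tertiary cation. This cation is captured by the carbonyl oxygen of the tert-butyl ester on the quaternary carbon in a six-membered closure that forms the tertiary C–O bond of the 1,4-dioxan-2-one ring, and the resulting dialkoxycarbenium ion loses isobutene. The closest known reaction types are the photoredox radical-polar crossover carbolactonisation of alkenoic acids with α-bromo carbonyl compounds and the oxidative radical cyclisation–lactonisation mediated by Mn(OAc)3; new are the intramolecular 7-endo closure by a ketone α-radical and the bridging lactonisation through a tert-butyl ester in the same operation. The one new stereocenter, the methyl-bearing carbon, is set by the (R) quaternary carbon, because the ester can reach only that face of the planar cation from which the lactone can bridge the seven-membered ring. The step needs 7-endo rather than 6-exo attack on the isopropenyl group (secured by its 1,1-disubstitution and by the ketone lying inside the forming ring), no attack on the two other alkenes (the enoate is polarity-mismatched with the electrophilic radical and the allylic acetate alkene is out of reach), and ring closure faster than 1,5-hydrogen transfer from the ether CH (carbon-to-carbon hydrogen transfer to a stabilised α-keto radical is intrinsically slow).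

Step 9
Reactants: 14 bicyclic keto lactone
Product: 15 bicyclic hydroxy lactone
Conditions: (R)-2-methyl-CBS-oxazaborolidine (0.5 equiv), catecholborane (2 equiv), toluene, −78 °C; then MeOH
Reagents that add atoms: none
Why: Corey–Bakshi–Shibata reduction, in which the ketone binds anti to its large substituent (the quaternary bridgehead) and hydride goes to the face that gives the (S) carbinol; reagent control is chosen because the two faces of the bridged ketone are sterically similar, and catecholborane at −78 °C leaves esters, lactone and alkenes alone.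

Step 10
Reactants: 15 bicyclic hydroxy lactone
Product: 16 target CNP0105745.1
Conditions: iBu2AlH (6 equiv), CH2Cl2, −78 °C; aq. KNaC4H4O6
Reagents that add atoms: none
Why: Hydride reduction with diisobutylaluminium hydride, which at −78 °C cleaves the unhindered acetate and reduces the conjugated ethyl ester 1,2 to the allylic alcohol, whereas the bridged lactone, a tert-alkyl ester of an α-quaternary acid, should react much more slowly.

**Compound list**

1 | neryl acetate, (2Z)-3,7-dimethylocta-2,6-dien-1-yl acetate | CC(C)=CCC/C(C)=C\COC(C)=O | starting material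
2 | (2Z)-5-[(2S)-3,3-dimethyloxiran-2-yl]-3-methylpent-2-en-1-yl acetate | CC1(C)O[C@H]1CC/C(C)=C\COC(C)=O | intermediate
3 | (2Z,6S)-3,7-dimethyl-6-(trimethylsilyloxy)octa-2,7-dien-1-yl acetate | C=C(C)[C@@H](O[Si](C)(C)C)CC/C(C)=C\COC(C)=O | intermediate
4 | (2Z,6S)-6-hydroxy-3,7-dimethylocta-2,7-dien-1-yl acetate | C=C(C)[C@@H](O)CC/C(C)=C\COC(C)=O | intermediate
5 | tert-butyl acetoacetate | CC(=O)CC(=O)OC(C)(C)C | starting material
6 | tert-butyl 2-diazo-3-oxobutanoate | CC(=O)C(=[N+]=[N-])C(=O)OC(C)(C)C | intermediate
7 | tert-butyl 2-{[(3S,6Z)-8-acetoxy-2,6-dimethylocta-1,6-dien-3-yl]oxy}-3-oxobutanoate (both C-2 epimers) | CC(=O)C(O[C@@H](CC/C(C)=C\COC(C)=O)C(C)=C)C(=O)OC(C)(C)C | intermediate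
8 | acrolein | C=CC=O | starting material
9 | tert-butyl (2R)-2-acetyl-2-{[(3S,6Z)-8-acetoxy-2,6-dimethylocta-1,6-dien-3-yl]oxy}-5-oxopentanoate | O=CCC[C@@](C(C)=O)(C(=O)OC(C)(C)C)O[C@@H](CC/C(C)=C\COC(C)=O)C(C)=C | intermediate
10 | ethyl 2-[bis(2,2,2-trifluoroethoxy)phosphoryl]propanoate | CCOC(=O)C(C)P(=O)(OCC(F)(F)F)OCC(F)(F)F | starting material
11 | 7-tert-butyl 1-ethyl (2Z,6R)-6-acetyl-6-{[(3S,6Z)-8-acetoxy-2,6-dimethylocta-1,6-dien-3-yl]oxy}-2-methylhept-2-enedioate | C/C(=C/CC[C@@](C(C)=O)(C(=O)OC(C)(C)C)O[C@@H](CC/C(C)=C\COC(C)=O)C(C)=C)C(=O)OCC | intermediate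
12 | 7-tert-butyl 1-ethyl (2Z,6R)-6-{[(3S,6Z)-8-acetoxy-2,6-dimethylocta-1,6-dien-3-yl]oxy}-2-methyl-6-[1-(trimethylsilyloxy)ethenyl]hept-2-enedioate | C/C(=C/CC[C@@](C(=C)O[Si](C)(C)C)(C(=O)OC(C)(C)C)O[C@@H](CC/C(C)=C\COC(C)=O)C(C)=C)C(=O)OCC | intermediate
13 | 7-tert-butyl 1-ethyl (2Z,6R)-6-{[(3S,6Z)-8-acetoxy-2,6-dimethylocta-1,6-dien-3-yl]oxy}-6-(bromoacetyl)-2-methylhept-2-enedioate | C/C(=C/CC[C@@](C(=O)CBr)(C(=O)OC(C)(C)C)O[C@@H](CC/C(C)=C\COC(C)=O)C(C)=C)C(=O)OCC | intermediate
14 | ethyl (2Z)-5-[(1R,5R,9S)-9-[(3Z)-5-acetoxy-3-methylpent-3-en-1-yl]-5-methyl-2,7-dioxo-6,8-dioxabicyclo[3.2.2]nonan-1-yl]-2-methylpent-2-enoate | C/C(=C/CC[C@@]12O[C@@H](CC/C(C)=C\COC(C)=O)[C@@](C)(CCC1=O)OC2=O)C(=O)OCC | intermediate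
15 | ethyl (2Z)-5-[(1R,2S,5R,9S)-9-[(3Z)-5-acetoxy-3-methylpent-3-en-1-yl]-2-hydroxy-5-methyl-7-oxo-6,8-dioxabicyclo[3.2.2]nonan-1-yl]-2-methylpent-2-enoate | C/C(=C/CC[C@@]12O[C@@H](CC/C(C)=C\COC(C)=O)[C@@](C)(CC[C@@H]1O)OC2=O)C(=O)OCC | intermediate
16 | (1R,2S,5R,9S)-2-hydroxy-1-[(3Z)-5-hydroxy-4-methylpent-3-en-1-yl]-9-[(3Z)-5-hydroxy-3-methylpent-3-en-1-yl]-5-methyl-6,8-dioxabicyclo[3.2.2]nonan-7-one (CNP0105745.1) | C/C(=C/CC[C@@]12O[C@@H](CC/C(C)=C\CO)[C@@](C)(CC[C@@H]1O)OC2=O)CO | target

**Step count**

Total steps: 10. Longest linear sequence: 9 steps (1 → 2 → 4 → 7 → 9 → 11 → 13 → 14 → 15 → 16; step 3 makes the side branch 6).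

**Steps most likely to fail**

1. Step 8 (proposed new method). What may go wrong: hydrogen transfer from the ether CH to the α-keto radical or proton loss from the tertiary cation may outrun ring closure and lactonisation. The fallback uses known chemistry and goes through a temporary cyclopropane bond. It sets out from methyl ketone 11: detrifluoroacetylative diazo transfer (LiN(SiMe3)2, CF3CO2CH2CF3, THF, −78 °C; then MsN3, Et3N, MeCN) should give the diazomethyl ketone F1. Cu(acac)2 (5 mol %) in toluene at 90 °C with slow addition should then cyclopropanate the isopropenyl group intramolecularly to the cyclopropyl ketone F2; this makes the CH2–CH bond in a six-membered closure, and copper carbenoids seldom insert into C–H bonds. CF3CO2H in CH2Cl2 (0 °C to rt) then cleaves the tert-butyl ester and opens the protonated cyclopropyl ketone at its methyl-bearing carbon, the carboxylic acid capturing the tertiary cation with ring expansion to the oxepanone. The fallback comes back to the route at 14.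

2. Step 5. What may go wrong: poor facial selectivity at the new quaternary carbon, or sigmatropic shift of the enol before it adds to acrolein. The fallback gives up catalyst control and sets out from 7: an achiral amine (DABCO, 10 mol %, CH2Cl2, −20 °C, acrolein in large excess to outpace the rearrangement) should give 9 together with its epimer at the quaternary carbon, the (2S) aldehyde F3. Because the ether carbinol center is fixed, the two are diastereomers and are separated by chromatography (preparative HPLC if needed). The fallback comes back to the route at 9.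

3. Step 10. What may go wrong: over-reduction, that is hydride attack on the lactone carbonyl once the neighbouring hydroxyl has become an aluminium alkoxide that can activate it. The fallback avoids an aluminium hydride and sets out from 15: LiOH in THF–H2O (0 °C to rt) should hydrolyse the acetate and the ethyl ester but not the hindered lactone, giving the hydroxy acid F4. iBuOCOCl and N-methylmorpholine in THF at −15 °C should activate only the carboxylate as the mixed anhydride F5, which NaBH4 (THF–H2O, 0 °C) reduces to the allylic alcohol; NaBH4 does not touch the lactone. The fallback comes back to the route at 16.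

**Further compounds**

F1 | step 8 | 7-tert-butyl 1-ethyl (2Z,6R)-6-{[(3S,6Z)-8-acetoxy-2,6-dimethylocta-1,6-dien-3-yl]oxy}-6-(diazoacetyl)-2-methylhept-2-enedioate | C/C(=C/CC[C@@](C(=O)C=[N+]=[N-])(C(=O)OC(C)(C)C)O[C@@H](CC/C(C)=C\COC(C)=O)C(C)=C)C(=O)OCC
F2 | step 8 | tert-butyl (2S,4R)-2-[(3Z)-5-acetoxy-3-methylpent-3-en-1-yl]-4-[(3Z)-5-ethoxy-4-methyl-5-oxopent-3-en-1-yl]-1-methyl-5-oxo-3-oxabicyclo[4.1.0]heptane-4-carboxylate (mixture at the two ring-fusion carbons) | C/C(=C/CC[C@@]1(C(=O)OC(C)(C)C)O[C@@H](CC/C(C)=C\COC(C)=O)C2(C)CC2C1=O)C(=O)OCC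
F3 | step 5 | tert-butyl (2S)-2-acetyl-2-{[(3S,6Z)-8-acetoxy-2,6-dimethylocta-1,6-dien-3-yl]oxy}-5-oxopentanoate | O=CCC[C@](C(C)=O)(C(=O)OC(C)(C)C)O[C@@H](CC/C(C)=C\COC(C)=O)C(C)=C
F4 | step 10 | (2Z)-5-[(1R,2S,5R,9S)-2-hydroxy-9-[(3Z)-5-hydroxy-3-methylpent-3-en-1-yl]-5-methyl-7-oxo-6,8-dioxabicyclo[3.2.2]nonan-1-yl]-2-methylpent-2-enoic acid | C/C(=C/CC[C@@]12O[C@@H](CC/C(C)=C\CO)[C@@](C)(CC[C@@H]1O)OC2=O)C(=O)O
F5 | step 10 | mixed anhydride of F4 with isobutyl hydrogen carbonate | C/C(=C/CC[C@@]12O[C@@H](CC/C(C)=C\CO)[C@@](C)(CC[C@@H]1O)OC2=O)C(=O)OC(=O)OCC(C)C
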